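**Retrosynthetic overview**
1. The strategy rests on O1 of ring C: it bridges C2 and C8a, and C8a is ortho to C4a, which carries the C4 carbonyl, so a C8a–F bond is activated for SNAr and O1 can come from water.
2. Target 9 ⇒ enaminone 7 + water, cutting O1–C2 and O1–C8a; ring C is the only ring formed and it is formed last, with the 7-prenyloxy group already in place.
3. Enaminone 7 ⇒ deoxybenzoin 5 + DMF dimethyl acetal 6, which supplies the future C2.
4. Deoxybenzoin 5 ⇒ aryl methyl ketone 3 + 4-bromoveratrole 4 (C3–C1' bond by palladium-catalysed enolate arylation).
5. Ketone 3 ⇒ 2'-fluoro-4'-hydroxyacetophenone 1 + prenyl bromide 2 (O-alkylation).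

Key step: step 4

Remark: intermediate 8 is present in the flask as its potassium enolate; it is listed as the neutral (Z)-enol.

**Step 1**
Reactants: 1 2'-fluoro-4'-hydroxyacetophenone; 2 prenyl bromide (1-bromo-3-methylbut-2-ene)
Product: 3 1-[2-fluoro-4-(3-methylbut-2-enyloxy)phenyl]ethanone
Conditions: K2CO3, acetone, reflux
Reagents that add atoms: none
Why: Williamson ether synthesis: K2CO3 deprotonates only the phenol, which the para acetyl group acidifies, and the phenoxide displaces bromide from the primary allylic carbon by SN2, while the ketone, the aryl fluoride and the trisubstituted alkene are inert at acetone reflux.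

**Step 2**
Reactants: 3 1-[2-fluoro-4-(3-methylbut-2-enyloxy)phenyl]ethanone (1.2 equiv); 4 4-bromo-1,2-dimethoxybenzene
Product: 5 2-(3,4-dimethoxyphenyl)-1-[2-fluoro-4-(3-methylbut-2-enyloxy)phenyl]ethanone
Conditions: Pd2(dba)3 (cat.), Xantphos (cat.), K3PO4, toluene, 80 °C
Reagents that add atoms: none
Why: Palladium-catalysed α-arylation of a ketone enolate (Buchwald–Hartwig-type C–C coupling): zerovalent palladium inserts into the C–Br bond of 4, the potassium enolate of 3 replaces bromide on palladium and reductive elimination forms the benzylic C–C bond, with the wide-bite-angle Xantphos and the small excess of 3 favouring monoarylation, the weak phosphate base sparing the ortho C–F bond, and C–Br insertion expected to outrun ionisation of the hindered prenyl ether.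

**Step 3**
Reactants: 5 2-(3,4-dimethoxyphenyl)-1-[2-fluoro-4-(3-methylbut-2-enyloxy)phenyl]ethanone; 6 N,N-dimethylformamide dimethyl acetal
Product: 7 (E)-3-(dimethylamino)-2-(3,4-dimethoxyphenyl)-1-[2-fluoro-4-(3-methylbut-2-enyloxy)phenyl]prop-2-en-1-one
Conditions: 6 (3 equiv), toluene, 100 °C, MeOH distilled off
Reagents that add atoms: none
Why: Enaminone formation by condensation of an active methylene with an amide acetal: the methylene of 5, acidified by the ketone and the aryl ring, adds to the methoxy-iminium ion released from 6 and two molecules of methanol are lost to give the conjugated vinylogous amide as the thermodynamic (E)-isomer, under neutral conditions that leave the prenyl ether and the C–F bond alone.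

**Step 4**
Reactants: 7 (E)-3-(dimethylamino)-2-(3,4-dimethoxyphenyl)-1-[2-fluoro-4-(3-methylbut-2-enyloxy)phenyl]prop-2-en-1-one
Product: 9 7-prenyloxy-3',4'-dimethoxyisoflavone, via hydroxymethylene ketone 8 (not isolated)
Conditions: K2CO3 (3 equiv), DMF–H2O (10:1), 100 °C
Reagents that add atoms: water (O)
Why: Hydroxide generated from carbonate and water adds in conjugate fashion to the amine-bearing carbon of the vinylogous amide (the future C2) and the adduct expels dimethylamine, which forms O1–C2 and gives the potassium enolate of hydroxymethylene ketone 8. The enolate oxygen, cis to the aroyl group, then attacks the fluorine-bearing carbon (the future C8a), the Meisenheimer adduct is stabilised by the ortho ketone, and loss of fluoride forms O1–C8a and the 4-pyranone. The closest known reaction type is the addition–elimination and SNAr cyclisation of 2-haloaroyl enaminones, which gives 4-quinolones with amines and chromones with water or hydroxide. Ring C closes by a six-membered intramolecular SNAr (O-attack at C8a with fluoride as leaving group), and no stereocentre is formed. The step needs hydroxide to attack the enaminone carbon without cleaving the formyl carbon from 8 or opening the product, which the carbonate buffer and the small amount of water should secure. The site of closure is fixed by the single fluorine ortho to the ketone, and with no acid and no free phenol present the prenyl ether should stay untouched.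

**Compound list**
1 | 2'-fluoro-4'-hydroxyacetophenone | CC(=O)c1ccc(O)cc1F | starting material
2 | prenyl bromide (1-bromo-3-methylbut-2-ene) | CC(C)=CCBr | starting material
3 | 1-[2-fluoro-4-(3-methylbut-2-enyloxy)phenyl]ethanone | CC(=O)c1ccc(OCC=C(C)C)cc1F | intermediate
4 | 4-bromo-1,2-dimethoxybenzene (4-bromoveratrole) | COc1ccc(Br)cc1OC | starting material
5 | 2-(3,4-dimethoxyphenyl)-1-[2-fluoro-4-(3-methylbut-2-enyloxy)phenyl]ethanone | COc1ccc(CC(=O)c2ccc(OCC=C(C)C)cc2F)cc1OC | intermediate
6 | N,N-dimethylformamide dimethyl acetal | COC(OC)N(C)C | starting material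
7 | (E)-3-(dimethylamino)-2-(3,4-dimethoxyphenyl)-1-[2-fluoro-4-(3-methylbut-2-enyloxy)phenyl]prop-2-en-1-one | CN(C)/C=C(\c1ccc(OC)c(OC)c1)C(=O)c1ccc(OCC=C(C)C)cc1F | intermediate
8 | (Z)-2-(3,4-dimethoxyphenyl)-1-[2-fluoro-4-(3-methylbut-2-enyloxy)phenyl]-3-hydroxyprop-2-en-1-one (formed as its potassium enolate) | O/C=C(/c1ccc(OC)c(OC)c1)C(=O)c1ccc(OCC=C(C)C)cc1F | intermediate
9 | 7-prenyloxy-3',4'-dimethoxyisoflavone | COc1ccc(-c2coc3cc(OCC=C(C)C)ccc3c2=O)cc1OC | target

**Total step count:** 4
**Longest linear sequence:** 4 steps (from 1)

**Steps most likely to fail**

Step 4. The risk is that aqueous base cleaves the formyl carbon from enolate 8 (retro-Claisen loss of formate, returning 5) faster than the ring closes, the SNAr being slowed by the para alkoxy group that weakens the ketone's pull. The fallback brings O1 in from a formate ester under anhydrous conditions, so no hydroxide is present. It sets out from 5: Claisen formylation with ethyl formate (CCOC=O) and NaH in THF at 0 °C to room temperature should give the sodium enolate of 8, and dilution with dry DMF and warming to 80–100 °C should close ring C by the same intramolecular SNAr. It comes back to the route at 9. This fallback makes no compound outside the compound list (F0).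

Step 2. The risk is ionisation of the prenyl aryl ether by zerovalent palladium with transfer of the prenyl group to the enolate carbon, alongside over-arylation of the more acidic product. The fallback carries the phenol through the coupling as a benzyl ether, which zerovalent palladium does not ionise, and installs the prenyl group afterwards. It sets out from 1: benzyl bromide (BrCc1ccccc1) and K2CO3 in acetone should give 1-[4-(benzyloxy)-2-fluorophenyl]ethanone F1. The same Pd2(dba)3/Xantphos/K3PO4 arylation with 4 should give 1-[4-(benzyloxy)-2-fluorophenyl]-2-(3,4-dimethoxyphenyl)ethanone F2. Hydrogenolysis (H2 at 1 atm, palladium on carbon Pd/C, ethyl acetate, room temperature, stopped at consumption of F2 to spare the ketone) should give 2-(3,4-dimethoxyphenyl)-1-(2-fluoro-4-hydroxyphenyl)ethanone F3. O-Prenylation of F3 with 2 and K2CO3 in acetone, where only the phenol is deprotonated, comes back to the route at 5.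

Step 3. The risk is incomplete condensation at the hindered methylene flanked by two aryl-bearing groups, with liberated methoxide attacking the activated C–F bond on prolonged heating. The fallback reverses the order of the two C–C bond formations: the aminomethylene unit goes onto the unhindered methyl ketone and the aryl group is then attached by cross-coupling. It sets out from 3: condensation with 6 in toluene at 90 °C should give (E)-3-(dimethylamino)-1-[2-fluoro-4-(3-methylbut-2-enyloxy)phenyl]prop-2-en-1-one F4. Electrophilic α-iodination with N-iodosuccinimide (O=C1CCC(=O)N1I, 1.0 equiv) in CH2Cl2 at 0 °C, where the enaminone carbon is far more nucleophilic than the prenyl alkene, should give (Z)-3-(dimethylamino)-1-[2-fluoro-4-(3-methylbut-2-enyloxy)phenyl]-2-iodoprop-2-en-1-one F5. Suzuki–Miyaura coupling of F5 with 3,4-dimethoxyphenylboronic acid (COc1ccc(B(O)O)cc1OC), using Pd(PPh3)4 and K3PO4 in 1,4-dioxane with a few equivalents of water at 70 °C, comes back to the route at 7. Any ring closure that begins under these basic conditions would lead on to 9.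

**Further compounds**
F0 | step 4 | none | none
F1 | step 2 | 1-[4-(benzyloxy)-2-fluorophenyl]ethanone | CC(=O)c1ccc(OCc2ccccc2)cc1F
F2 | step 2 | 1-[4-(benzyloxy)-2-fluorophenyl]-2-(3,4-dimethoxyphenyl)ethanone | COc1ccc(CC(=O)c2ccc(OCc3ccccc3)cc2F)cc1OC
F3 | step 2 | 2-(3,4-dimethoxyphenyl)-1-(2-fluoro-4-hydroxyphenyl)ethanone | COc1ccc(CC(=O)c2ccc(O)cc2F)cc1OC
F4 | step 3 | (E)-3-(dimethylamino)-1-[2-fluoro-4-(3-methylbut-2-enyloxy)phenyl]prop-2-en-1-one | CN(C)/C=C/C(=O)c1ccc(OCC=C(C)C)cc1F
F5 | step 3 | (Z)-3-(dimethylamino)-1-[2-fluoro-4-(3-methylbut-2-enyloxy)phenyl]-2-iodoprop-2-en-1-one | CN(C)/C=C(\I)C(=O)c1ccc(OCC=C(C)C)cc1F
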